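The carbocycle is disconnected at C7=C8, the one ring bond that carries no stereochemistry once the 7,8-trans-diol is traced back to an epoxide. Ring-closing metathesis between a vinyl group on C8a and the terminal alkene of a C4a side chain closes the six-membered ring in one operation. It exploits the fact that C4a and C8a of the 4-pyranone ring hold the two alkenes on adjacent, coplanar positions, while the cis-5,6-dioxolane turns the side-chain alkene toward C8a. The precursor is a 6-(arylethyl)-4-pyranone carrying a C8a vinyl group and a (4S,5R)-2,2-dimethyl-5-vinyl-1,3-dioxolane on C4a; the product acetonide then steers anti epoxidation and hydrolysis at C8.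

Key step: step 9

Remark: in the names of monocyclic pyranones, pyran C2, C3 and C6 are the later chromone C8a, C4a and C2, and side-chain C1 and C2 become C5 and C6; compounds 1, 3, 6 and 13 are taken to be catalogue chemicals.
Remark: 17 (dioxolane 4S,5R) and 18 (5S,6R) correspond to 5S,6S of the target; descriptor changes at C6 and C7 along the route are CIP priority effects, and only C8 is inverted (step 11).

Step 1
Reactants: 1 3-(benzyloxy)-4-methoxybenzyl alcohol
Product: 2 3-(benzyloxy)-4-methoxybenzyl bromide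
Conditions: PBr3 (0.4 equiv), CH2Cl2, 0 °C
Reagents that add atoms: phosphorus tribromide, BrP(Br)Br
Why: Conversion of a primary benzylic alcohol into the bromide through a phosphite ester and SN2 displacement by bromide, which leaves the aryl benzyl and methyl ethers untouched.

Step 2
Reactants: 3 2,2,6-trimethyl-4H-1,3-dioxin-4-one; 2 3-(benzyloxy)-4-methoxybenzyl bromide
Product: 5 6-[2-(3-benzyloxy-4-methoxyphenyl)ethyl]-2,2-dimethyl-4H-1,3-dioxin-4-one, via lithium dienolate 4 (not isolated)
Conditions: LiN(iPr)2 (1.1 equiv), THF–DMPU, −78 °C; then 2, −78 → −20 °C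
Reagents that add atoms: none
Why: Vinylogous (γ) alkylation of the dioxinone dienolate, which in the presence of the polar co-solvent should react at its exocyclic methylene carbon with the reactive benzylic bromide in an SN2 step.

Step 3
Reactants: 5 6-[2-(3-benzyloxy-4-methoxyphenyl)ethyl]-2,2-dimethyl-4H-1,3-dioxin-4-one; 6 (E)-1,3,3-trimethoxyprop-1-ene
Product: 10 6-[2-(3-benzyloxy-4-methoxyphenyl)ethyl]-4-oxo-4H-pyran-3-carbaldehyde, via acylketene 7 (not isolated), via methoxy cycloadduct 8 (not isolated), via dimethyl acetal 9 (not isolated)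
Conditions: 6 (3 equiv), toluene, 110 °C; then 1 M HCl (aq)–THF, 23 °C
Reagents that add atoms: water, O
Why: Thermal retro-[4+2] of the dioxinone releases acetone and the acylketene, which should undergo a hetero-Diels–Alder reaction with the enol ether (acetal-bearing carbon to the ketene carbon, acyl oxygen to the methoxy-bearing carbon), after which acid eliminates methanol to the 4-pyranone and hydrolyses the acetal.

Step 4
Reactants: 10 6-[2-(3-benzyloxy-4-methoxyphenyl)ethyl]-4-oxo-4H-pyran-3-carbaldehyde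
Product: 11 racemic (3Z)-6-[2-(3-benzyloxy-4-methoxyphenyl)ethyl]-3-(hydroxymethylidene)-2-vinyl-2,3-dihydro-4H-pyran-4-one (hydrogen-bonded enol)
Conditions: CH2=CHMgBr (2.2 equiv), CuI (1.1 equiv), THF, −40 °C; then 10, −78 °C; NH4Cl (aq)
Reagents that add atoms: vinylmagnesium bromide, C=C[Mg]Br
Why: Organocuprate 1,4-addition: the unsubstituted pyran C2 (later C8a) is the β-carbon of an enone activated by both the ring ketone and the formyl group, so the soft divinylcuprate should add there and not at the formyl carbon or the substituted C6, and the racemic centre it creates is erased in step 5.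

Step 5
Reactants: 11 racemic (3Z)-6-[2-(3-benzyloxy-4-methoxyphenyl)ethyl]-3-(hydroxymethylidene)-2-vinyl-2,3-dihydro-4H-pyran-4-one
Product: 12 6-[2-(3-benzyloxy-4-methoxyphenyl)ethyl]-4-oxo-2-vinyl-4H-pyran-3-carbaldehyde
Conditions: DDQ (1.1 equiv), 1,4-dioxane, 23 °C
Reagents that add atoms: none
Why: Quinone dehydrogenation of a 2-formyl ketone: hydride abstraction from the allylic, oxygen-bearing C2–H of the enol and loss of the enol proton should restore the fully conjugated 4-pyranone.

Step 6
Reactants: 13 (E)-2-[3-(tert-butyldimethylsilyloxy)prop-1-en-1-yl]-4,4,5,5-tetramethyl-1,3,2-dioxaborolane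
Product: 14 (E)-2-[3-(tert-butyldimethylsilyloxy)prop-2-en-1-yl]-4,4,5,5-tetramethyl-1,3,2-dioxaborolane
Conditions: [Ir(cod)(PPh2Me)2]PF6 (3 mol%, activated with H2), THF, 23 °C
Reagents that add atoms: none
Why: Iridium hydride-catalysed alkene isomerisation (addition–elimination) moves the double bond into conjugation with oxygen and should give the E-configured γ-silyloxyallylboronate needed for anti selectivity.

Step 7
Reactants: 12 6-[2-(3-benzyloxy-4-methoxyphenyl)ethyl]-4-oxo-2-vinyl-4H-pyran-3-carbaldehyde; 14 (E)-2-[3-(tert-butyldimethylsilyloxy)prop-2-en-1-yl]-4,4,5,5-tetramethyl-1,3,2-dioxaborolane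
Product: 15 6-[2-(3-benzyloxy-4-methoxyphenyl)ethyl]-3-[(1S,2R)-2-(tert-butyldimethylsilyloxy)-1-hydroxybut-3-en-1-yl]-2-vinyl-4H-pyran-4-one
Conditions: (R)-TRIP phosphoric acid [(R)-3,3'-bis(2,4,6-triisopropylphenyl)-1,1'-binaphthyl-2,2'-diyl hydrogen phosphate] (5 mol%), 14 (1.5 equiv), 4 Å molecular sieves, toluene, −30 → 0 °C; neutral aqueous work-up
Reagents that add atoms: none
Why: Chiral phosphoric acid-catalysed allylboration through a closed chair transition state, in which the E geometry of 14 sets the anti (erythro) relation of the two oxygens and the (R)-catalyst, by analogy with aryl aldehydes, is expected to direct attack to the Re face of the formyl group, giving 1S (later C5) and 2R (later C6); the configuration is to be verified on 15, and the mirror-image catalyst is the remedy if the sense is opposite.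

Step 8
Reactants: 15 6-[2-(3-benzyloxy-4-methoxyphenyl)ethyl]-3-[(1S,2R)-2-(tert-butyldimethylsilyloxy)-1-hydroxybut-3-en-1-yl]-2-vinyl-4H-pyran-4-one
Product: 17 6-[2-(3-benzyloxy-4-methoxyphenyl)ethyl]-3-[(4S,5R)-2,2-dimethyl-5-vinyl-1,3-dioxolan-4-yl]-2-vinyl-4H-pyran-4-one, via free diol 16 (not isolated)
Conditions: HF·pyridine, pyridine, THF, 0 → 23 °C; evaporate; then 2,2-dimethoxypropane, PPTS (cat.), CH2Cl2, 23 °C
Reagents that add atoms: 2,2-dimethoxypropane, COC(C)(C)OC
Why: Fluoride cleavage of the silyl ether under non-basic conditions (so that the C5 hydroxyl cannot add to the C8a vinyl group in an oxa-Michael reaction), followed by acid-catalysed transketalisation of the anti-diol to the cis-dioxolane without touching either stereocentre.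

Step 9
Reactants: 17 6-[2-(3-benzyloxy-4-methoxyphenyl)ethyl]-3-[(4S,5R)-2,2-dimethyl-5-vinyl-1,3-dioxolan-4-yl]-2-vinyl-4H-pyran-4-one
Product: 18 (5S,6R)-2-[2-(3-benzyloxy-4-methoxyphenyl)ethyl]-5,6-(isopropylidenedioxy)-5,6-dihydro-4H-chromen-4-one (cis-fused acetonide, C7=C8 alkene)
Conditions: second-generation Grubbs catalyst (H2IMes)(PCy3)Cl2Ru=CHPh (5 mol%), CH2Cl2 (5 mM), 40 °C
Reagents that add atoms: none
Why: Ring-closing olefin metathesis by the metallacyclobutane ([2+2]/retro-[2+2]) pathway: the ruthenium alkylidene should load on the non-conjugated vinyl group at the dioxolane (future C7), add across the C8a vinyl group and release ethene, whose loss makes the closure irreversible. The closest known reaction type is the metathesis closure of ortho-vinyl aryl dienes to 1,2-dihydronaphthalenes and of sugar-derived dienes to cyclohexene diol acetonides. The one ring closed is the six-membered carbocycle C4a–C5–C6–C7=C8–C8a, formed by joining the alkene carbons C7 and C8 (cyclohexene closure with an endocyclic cis alkene, cis-fused to the dioxolane). No stereocentre is created; C5 (S) and C6 (R) come unchanged from step 7 because no bond to either carbon is made or broken. The step needs ring closure to win over intermolecular metathesis and over alkene migration toward the aromatic chromone; the substrate secures this because C4a and C8a fix the two chains on adjacent sp2 carbons, the cis-dioxolane turns the C6 vinyl group toward C8a, both alkenes are monosubstituted, and the reaction is run dilute and neutral.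

Step 10
Reactants: 18 (5S,6R)-2-[2-(3-benzyloxy-4-methoxyphenyl)ethyl]-5,6-(isopropylidenedioxy)-5,6-dihydro-4H-chromen-4-one
Product: 19 (5S,6S,7R,8R)-2-[2-(3-benzyloxy-4-methoxyphenyl)ethyl]-7,8-epoxy-5,6-(isopropylidenedioxy)-5,6,7,8-tetrahydro-4H-chromen-4-one (epoxide anti to the acetonide)
Conditions: mCPBA (2 equiv), NaHCO3, CH2Cl2, 0 → 23 °C
Reagents that add atoms: 3-chloroperoxybenzoic acid, OOC(=O)c1cccc(Cl)c1
Why: Prilezhaev epoxidation of the cis-disubstituted C7=C8 alkene, in which the cis-fused dioxolane shields its own face so that the peracid should add anti to it and set C7 and C8, while the vinylogous-ester double bonds of the pyranone are too electron-poor to react.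

Step 11
Reactants: 19 (5S,6S,7R,8R)-2-[2-(3-benzyloxy-4-methoxyphenyl)ethyl]-7,8-epoxy-5,6-(isopropylidenedioxy)-5,6,7,8-tetrahydro-4H-chromen-4-one
Product: 21 (5S,6S,7R,8S)-2-[2-(3-benzyloxy-4-methoxyphenyl)ethyl]-5,6,7,8-tetrahydroxy-5,6,7,8-tetrahydro-4H-chromen-4-one, via diol acetonide 20 (not isolated)
Conditions: 0.5 M H2SO4 (aq)–THF (1:1), 0 → 40 °C
Reagents that add atoms: water, O
Why: Acid-catalysed SN2-type epoxide hydrolysis in which water should attack C8, the carbon allylic to C4a=C8a, with inversion (C7 is deactivated by the neighbouring C6–O bond), giving the 7,8-trans diol with O7 anti to O6, after which warming hydrolyses the acetonide.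

Step 12
Reactants: 21 (5S,6S,7R,8S)-2-[2-(3-benzyloxy-4-methoxyphenyl)ethyl]-5,6,7,8-tetrahydroxy-5,6,7,8-tetrahydro-4H-chromen-4-one
Product: 22 (5S,6S,7R,8S)-5,6,7,8-tetrahydroxy-2-[2-(3-hydroxy-4-methoxyphenyl)ethyl]-5,6,7,8-tetrahydro-4H-chromen-4-one (CNP0224308.1)
Conditions: H2 (1 atm), 10% Pd/C, EtOAc–MeOH, 23 °C
Reagents that add atoms: none
Why: Catalytic hydrogenolysis of the aryl benzyl ether, mild enough that the 4-pyranone and the four secondary alcohols should stay intact.

Compound list
1 | 3-(benzyloxy)-4-methoxybenzyl alcohol | COc1ccc(CO)cc1OCc1ccccc1 | starting material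
2 | 3-(benzyloxy)-4-methoxybenzyl bromide | COc1ccc(CBr)cc1OCc1ccccc1 | intermediate
3 | 2,2,6-trimethyl-4H-1,3-dioxin-4-one | CC1=CC(=O)OC(C)(C)O1 | starting material
4 | lithium 2,2-dimethyl-6-methylidene-6H-1,3-dioxin-4-olate (dienolate of 3) | C=C1C=C([O-])OC(C)(C)O1.[Li+] | intermediate
5 | 6-[2-(3-benzyloxy-4-methoxyphenyl)ethyl]-2,2-dimethyl-4H-1,3-dioxin-4-one | COc1ccc(CCC2=CC(=O)OC(C)(C)O2)cc1OCc1ccccc1 | intermediate
6 | (E)-1,3,3-trimethoxyprop-1-ene | CO/C=C/C(OC)OC | starting material
7 | 5-(3-benzyloxy-4-methoxyphenyl)-3-oxopent-1-en-1-one (acylketene) | COc1ccc(CCC(=O)C=C=O)cc1OCc1ccccc1 | intermediate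
8 | racemic 6-[2-(3-benzyloxy-4-methoxyphenyl)ethyl]-3-(dimethoxymethyl)-2-methoxy-2,3-dihydro-4H-pyran-4-one (relative configuration not relevant) | COC1OC(CCc2ccc(OC)c(OCc3ccccc3)c2)=CC(=O)C1C(OC)OC | intermediate
9 | 6-[2-(3-benzyloxy-4-methoxyphenyl)ethyl]-3-(dimethoxymethyl)-4H-pyran-4-one | COC(OC)c1coc(CCc2ccc(OC)c(OCc3ccccc3)c2)cc1=O | intermediate
10 | 6-[2-(3-benzyloxy-4-methoxyphenyl)ethyl]-4-oxo-4H-pyran-3-carbaldehyde | O=Cc1coc(CCc2ccc(OC)c(OCc3ccccc3)c2)cc1=O | intermediate
11 | racemic (3Z)-6-[2-(3-benzyloxy-4-methoxyphenyl)ethyl]-3-(hydroxymethylidene)-2-vinyl-2,3-dihydro-4H-pyran-4-one | O/C=C1\C(=O)C=C(CCc2ccc(OC)c(OCc3ccccc3)c2)OC1C=C | intermediate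
12 | 6-[2-(3-benzyloxy-4-methoxyphenyl)ethyl]-4-oxo-2-vinyl-4H-pyran-3-carbaldehyde | C=Cc1oc(CCc2ccc(OC)c(OCc3ccccc3)c2)cc(=O)c1C=O | intermediate
13 | (E)-2-[3-(tert-butyldimethylsilyloxy)prop-1-en-1-yl]-4,4,5,5-tetramethyl-1,3,2-dioxaborolane | CC(C)(C)[Si](C)(C)OC/C=C/B1OC(C)(C)C(C)(C)O1 | starting material
14 | (E)-2-[3-(tert-butyldimethylsilyloxy)prop-2-en-1-yl]-4,4,5,5-tetramethyl-1,3,2-dioxaborolane | CC(C)(C)[Si](C)(C)O/C=C/CB1OC(C)(C)C(C)(C)O1 | intermediate
15 | 6-[2-(3-benzyloxy-4-methoxyphenyl)ethyl]-3-[(1S,2R)-2-(tert-butyldimethylsilyloxy)-1-hydroxybut-3-en-1-yl]-2-vinyl-4H-pyran-4-one | COc1ccc(CCc2cc(=O)c([C@H](O)[C@H](O[Si](C)(C)C(C)(C)C)C=C)c(C=C)o2)cc1OCc1ccccc1 | intermediate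
16 | 6-[2-(3-benzyloxy-4-methoxyphenyl)ethyl]-3-[(1S,2R)-1,2-dihydroxybut-3-en-1-yl]-2-vinyl-4H-pyran-4-one | COc1ccc(CCc2cc(=O)c([C@H](O)[C@H](O)C=C)c(C=C)o2)cc1OCc1ccccc1 | intermediate
17 | 6-[2-(3-benzyloxy-4-methoxyphenyl)ethyl]-3-[(4S,5R)-2,2-dimethyl-5-vinyl-1,3-dioxolan-4-yl]-2-vinyl-4H-pyran-4-one | COc1ccc(CCc2cc(=O)c([C@@H]3OC(C)(C)O[C@@H]3C=C)c(C=C)o2)cc1OCc1ccccc1 | intermediate
18 | (5S,6R)-2-[2-(3-benzyloxy-4-methoxyphenyl)ethyl]-5,6-(isopropylidenedioxy)-5,6-dihydro-4H-chromen-4-one | COc1ccc(CCc2cc(=O)c3c(o2)C=C[C@H]2OC(C)(C)O[C@@H]32)cc1OCc1ccccc1 | intermediate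
19 | (5S,6S,7R,8R)-2-[2-(3-benzyloxy-4-methoxyphenyl)ethyl]-7,8-epoxy-5,6-(isopropylidenedioxy)-5,6,7,8-tetrahydro-4H-chromen-4-one | COc1ccc(CCc2cc(=O)c3c(o2)[C@@H]4O[C@@H]4[C@H]5OC(C)(C)O[C@@H]35)cc1OCc1ccccc1 | intermediate
20 | (5S,6R,7S,8S)-2-[2-(3-benzyloxy-4-methoxyphenyl)ethyl]-7,8-dihydroxy-5,6-(isopropylidenedioxy)-5,6,7,8-tetrahydro-4H-chromen-4-one | COc1ccc(CCc2cc(=O)c3c(o2)[C@@H](O)[C@H](O)[C@H]5OC(C)(C)O[C@@H]35)cc1OCc1ccccc1 | intermediate
21 | (5S,6S,7R,8S)-2-[2-(3-benzyloxy-4-methoxyphenyl)ethyl]-5,6,7,8-tetrahydroxy-5,6,7,8-tetrahydro-4H-chromen-4-one | COc1ccc(CCc2cc(=O)c3c(o2)[C@@H](O)[C@H](O)[C@@H](O)[C@H]3O)cc1OCc1ccccc1 | intermediate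
22 | (5S,6S,7R,8S)-5,6,7,8-tetrahydroxy-2-[2-(3-hydroxy-4-methoxyphenyl)ethyl]-5,6,7,8-tetrahydro-4H-chromen-4-one | COc1ccc(CCc2cc(=O)c3c(o2)[C@@H](O)[C@H](O)[C@@H](O)[C@H]3O)cc1O | target

Total step count: 12. Longest linear sequence: 11 steps (steps 1–5 and 7–12 from alcohol 1; step 6 is a one-step side branch that prepares reagent 14).

Steps most likely to fail

1. Step 9 (ring-closing metathesis). The electron-poor, pyranone-conjugated C8a vinyl group may engage too slowly, so that the ruthenium alkylidene formed at C7 is consumed by intermolecular dimerisation or held in a chelate by the pyranone and dioxolane oxygens. The fallback sets out from dioxinone 5 and comes back at 18, building the carbocycle before the pyranone. The known chiral-pool-derived enone (4R,5S)-4,5-(isopropylidenedioxy)cyclohex-2-en-1-one F1 would be converted (TBSOTf, Et3N, CH2Cl2, −78 °C) into its cross-conjugated silyl dienol ether, (4R,5S)-1-(tert-butyldimethylsilyloxy)-4,5-(isopropylidenedioxy)cyclohexa-1,3-diene F2. Thermolysis of 5 in toluene at 110 °C in its presence should give acylketene 7, hetero-Diels–Alder addition across the silyl enol ether bond, and loss of silanol to deliver 18 directly.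

2. Step 7 (asymmetric anti-alkoxyallylboration). Facial selectivity may be poor because the pyranone carbonyl next to the formyl group can disturb the hydrogen-bonded catalyst–boronate assembly, or the hindered aldehyde may react only through the uncatalysed racemic pathway. The fallback sets out from aldehyde 12 and comes back at diol 16, using a stoichiometric chiral borane. Allyl(diisopropylamino)dimethylsilane is lithiated (n-BuLi, TMEDA) and treated with the enantiomer of B-methoxydiisopinocampheylborane that directs attack to the Re face (the (+)-reagent by the usual model) and BF3·OEt2. Addition to 12 at −78 °C should give the anti β-hydroxy allylsilane 6-[2-(3-benzyloxy-4-methoxyphenyl)ethyl]-3-[(1S,2R)-2-[(diisopropylamino)dimethylsilyl]-1-hydroxybut-3-en-1-yl]-2-vinyl-4H-pyran-4-one F3. Tamao oxidation under non-basic conditions (H2O2, KHF2, DMF) with retention at carbon should then give 16, which enters the second stage of step 8.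

3. Step 4 (vinyl cuprate addition). The cuprate may add 1,2 to the formyl group or add twice, and the enolate may fragment on warming. The fallback sets out from dioxinone 5 and comes back at 12, bringing in the vinyl group with the enol ether partner so that no organometallic meets the aldehyde. Methyl 3,3-dimethoxypropanoate is converted (MeNHOMe·HCl, iPrMgCl) into N,3,3-trimethoxy-N-methylpropanamide F4, and CH2=CHMgBr gives 5,5-dimethoxypent-1-en-3-one F5. Soft enolisation (TBSOTf, Et3N) then gives (Z)-tert-butyl[(5,5-dimethoxypenta-1,3-dien-3-yl)oxy]dimethylsilane F6. Thermolysis of 5 with F6 (toluene, 110 °C) and loss of silanol should give 6-[2-(3-benzyloxy-4-methoxyphenyl)ethyl]-3-(dimethoxymethyl)-2-vinyl-4H-pyran-4-one F7, and dilute aqueous acid then gives 12.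

Further compounds
F1 | step 9 | (4R,5S)-4,5-(isopropylidenedioxy)cyclohex-2-en-1-one | O=C1C=C[C@H]2OC(C)(C)O[C@H]2C1
F2 | step 9 | (4R,5S)-1-(tert-butyldimethylsilyloxy)-4,5-(isopropylidenedioxy)cyclohexa-1,3-diene (descriptors as in F1) | CC(C)(C)[Si](C)(C)OC1=C[C@@H]2OC(C)(C)O[C@@H]2C=C1
F3 | step 7 | 6-[2-(3-benzyloxy-4-methoxyphenyl)ethyl]-3-[(1S,2R)-2-[(diisopropylamino)dimethylsilyl]-1-hydroxybut-3-en-1-yl]-2-vinyl-4H-pyran-4-one | COc1ccc(CCc2cc(=O)c([C@H](O)[C@H]([Si](C)(C)N(C(C)C)C(C)C)C=C)c(C=C)o2)cc1OCc1ccccc1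
F4 | step 4 | N,3,3-trimethoxy-N-methylpropanamide | CON(C)C(=O)CC(OC)OC
F5 | step 4 | 5,5-dimethoxypent-1-en-3-one | C=CC(=O)CC(OC)OC
F6 | step 4 | (Z)-tert-butyl[(5,5-dimethoxypenta-1,3-dien-3-yl)oxy]dimethylsilane | C=C/C(O[Si](C)(C)C(C)(C)C)=C/C(OC)OC
F7 | step 4 | 6-[2-(3-benzyloxy-4-methoxyphenyl)ethyl]-3-(dimethoxymethyl)-2-vinyl-4H-pyran-4-one | COC(OC)c1c(C=C)oc(CCc2ccc(OC)c(OCc3ccccc3)c2)cc1=O
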